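**Assumption:** Locants follow neolignan usage: C7 is the benzylic carbinol carbon, C8 the ether carbon, C9 the CH2OH carbon. Ring A (4-hydroxy-3,5-dimethoxyphenyl) sits on C7; ring B (4-allyl-2,6-dimethoxyphenyl, primed locants) is bound to C8 through O4′. The SMILES is read as (7R,8S), the erythro isomer. Compounds 1, 3 and 6 are taken as purchasable.

## The problem

The skeleton is only the chain C7–C8–C9, with ring A and OH on C7, O4′ of ring B on C8 and OH on C9; the hard parts are the C8–O4′ bond and the C7/C8 pair. O4′ lies between the C3′ and C5′ methoxy groups, so a di-ortho-substituted phenol must be joined to a secondary stereogenic carbon. Because ring B is electron-rich, this ether can only be made by attack of the phenol oxygen on C8, not by arylating a C8 alcohol with retention. The pair is erythro (anti), whereas the usual single-stroke asymmetric entries to such a pair (closed-transition-state syn aldol, dihydroxylation of an E-alkene, outer-sphere reduction of an α-oxy-β-keto ester with dynamic resolution) all end in threo; erythro must therefore come from a chelate-controlled step or an inversion. C8 can control C7 through O4′, which is 1,2 to C7, whereas C7 is a benzylic carbinol para to the ring-A hydroxyl, labile through quinone methide formation, and is best made late. The feature that makes the key step possible is the position of C8 between C9 and C7: with C7 at the carboxyl oxidation level the C7–C8–C9 unit is glyceric acid, and C8 is a carbinol carbon α to an ester carbonyl, where even the hindered O4′ phenoxide substitutes by clean SN2 with inversion. The terminal allyl group on C1′ forbids hydrogenolysis, osmylation, ozonolysis, free boranes and isomerizing bases or metal hydrides, and the ring-A phenol must be masked by a group removed without acid or hydrogen.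

## Retrosynthesis

**12 ⇐ 11 (O–Si bonds on O4 of ring A and on O9).** The free p-hydroxybenzyl alcohol is the fragile array, so it is unmasked last. Silyl ethers are chosen over benzyl ethers because of the allyl group. The forward step must be non-acidic and non-reductive.

**11 ⇐ 10 (C7–H).** Making C7 by adding an aryl nucleophile to a C7 aldehyde would lean on Felkin–Anh control at a configurationally labile α-aryloxy aldehyde. As a ketone, C7 is flanked by O4′, and a metal held between the carbonyl oxygen and O4′ should deliver hydride to the erythro face. The forward step needs a chelating, non-basic hydride that leaves the alkene alone.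

**10 ⇐ 7 + 2, via 8 and 9 (C7–C1 of ring A).** This cut divides the molecule into two halves of similar size: an aryllithium from a purchasable bromophenol and an ester that already holds C8, O4′ and ring B. Unlike the C7–C8 (aldol) cut, it keeps C8 out of enolate chemistry. The forward reaction must stop at the ketone, hence the Weinreb amide.

**7 ⇐ 5 + 6 (C8–O4′, key disconnection).** Made here, the bond forms at a carbinol α to an ester with only a CH2OSi neighbour. Made later, C8 would carry a CH(OH)Ar neighbour, more hindrance and a hydroxyl ready to close an epoxide. The precursors are a pool-derived hydroxy ester and purchasable phenol 6. The forward reaction must go with clean inversion, so that the R carbinol becomes the S ether.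

**5 ⇐ 4 ⇐ 3 and 2 ⇐ 1.** These are protecting-group adjustments only: acetal hydrolysis and primary-selective silylation on the glycerate, and silylation of the ring-A bromophenol.

## Roads not taken

**Alternative 1:** Cut C7–C8 (most obvious). The forward key step is a boron-mediated auxiliary aldol of the aryloxyacetyl oxazolidinone A1 with aldehyde A2.
- The Z-enolate reacts through a closed chair transition state and gives the syn adduct A3, which maps onto the threo (7R,8R) diol, the C8 epimer of the target.
- Anti-selective glycolate aldols need an open transition state with a Lewis-acid-complexed aldehyde. The outcome is hard to predict with three Lewis-basic oxygens on the aryloxy group and a weakly electrophilic, electron-rich aldehyde.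
- The auxiliary is stoichiometric and must be attached and removed; the step count is about the same as the chosen plan.
- The chosen plan takes erythro from a chelate that the structure itself provides.

**Alternative 2:** Cut C8–O4′ after both centres are set catalytically. The sequence is asymmetric dihydroxylation of cinnamate A4 to threo diol A5, selective 2-O-sulfonylation to A6, and SN2 by 6 with inversion.
- The free C7 hydroxyl of A6 is placed for intramolecular displacement under the basic conditions that generate the phenoxide.
- The benzylic C7 on an oxygenated ring is a competing electrophilic site.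
- C8 of A6 is more hindered than C8 of 5.
- Curing this needs extra protection steps, so the route becomes longer than the chosen one.

**Alternative 3:** Cut C7–H with dynamic kinetic resolution. Racemic keto ester A7 (two steps from 6) would be reduced by Ru-catalysed transfer hydrogenation to A8.
- The appeal is that both centres come from a racemate in one catalytic step.
- Hydride is delivered without a chelate, so the polar Felkin–Anh arrangement (aryloxy anti to hydride) applies and the syn product A8 is expected, which is threo.
- Erythro would then need an extra inversion at C7, a benzylic carbinol where ionization competes with SN2, plus added steps.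
- The chosen plan reaches erythro directly.

Key step: step 4

## Route

Step 1
Reactants: 1 4-bromo-2,6-dimethoxyphenol
Product: 2 tert-butyl(4-bromo-2,6-dimethoxyphenoxy)dimethylsilane
Conditions: TBSCl, imidazole, DMF, rt
Reagents that add atoms: tert-butyldimethylsilyl chloride, CC(C)(C)[Si](C)(C)Cl
Why: Imidazole-promoted silylation of a phenol; the aryl silyl ether, shielded by both ortho-methoxy groups, should survive the aryllithium and hydride steps.

Step 2
Reactants: 3 methyl (R)-2,2-dimethyl-1,3-dioxolane-4-carboxylate
Product: 4 methyl (R)-2,3-dihydroxypropanoate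
Conditions: AcOH/H2O (4:1), 45 °C
Reagents that add atoms: none
Why: Acid-catalysed hydrolysis of the isopropylidene acetal; C8 is not involved, so the R configuration of the pool material is carried over unchanged.

Step 3
Reactants: 4 methyl (R)-2,3-dihydroxypropanoate
Product: 5 methyl (R)-3-[(tert-butyldiphenylsilyl)oxy]-2-hydroxypropanoate
Conditions: TBDPSCl, imidazole, CH2Cl2, 0 °C
Reagents that add atoms: tert-butyldiphenylsilyl chloride, CC(C)(C)[Si](Cl)(c1ccccc1)c1ccccc1
Why: Regioselective silylation: the bulky chlorosilane takes the primary C9 hydroxyl, while the C8 hydroxyl is secondary and deactivated by the ester; the bulky silyl group later keeps O9 out of any chelate.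

Step 4
Reactants: 5 methyl (R)-3-[(tert-butyldiphenylsilyl)oxy]-2-hydroxypropanoate; 6 4-allyl-2,6-dimethoxyphenol
Product: 7 methyl (S)-2-(4-allyl-2,6-dimethoxyphenoxy)-3-[(tert-butyldiphenylsilyl)oxy]propanoate
Conditions: PPh3, DIAD, toluene, 0 to 50 °C
Reagents that add atoms: none
Why: Mitsunobu reaction: PPh3 and DIAD form the betaine, which is protonated by phenol 6 and then activates the C8 hydroxyl of 5 as an oxyphosphonium leaving group. The phenoxide of 6 displaces it by SN2, so the C8–O4′ bond forms with inversion and the R carbinol becomes the S aryl ether of the target. The closest known reaction type is the Mitsunobu aryl etherification of lactate-type α-hydroxy esters with ortho-substituted phenols. No ring is closed. The one new stereocentre, C8, is controlled by the pool centre and the stereospecific inversion, and it later directs C7 in step 6. The selectivities needed are substitution over β-elimination and O- over C-alkylation. The adjacent ester carbonyl speeds SN2 and disfavours ionization at C8; both ortho positions and the para position of 6 are substituted, so only oxygen can be alkylated; and the only other hydroxyl of 5 is capped. The phenol is acidic enough for the betaine and the allyl group is inert to these reagents.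

Step 5
Reactants: 7 methyl (S)-2-(4-allyl-2,6-dimethoxyphenoxy)-3-[(tert-butyldiphenylsilyl)oxy]propanoate; 2 tert-butyl(4-bromo-2,6-dimethoxyphenoxy)dimethylsilane
Product: 10 (S)-2-(4-allyl-2,6-dimethoxyphenoxy)-1-[4-[(tert-butyldimethylsilyl)oxy]-3,5-dimethoxyphenyl]-3-[(tert-butyldiphenylsilyl)oxy]propan-1-one, via Weinreb amide 8 (not isolated), via aryllithium 9 (not isolated)
Conditions: MeNH(OMe)·HCl, i-PrMgCl, THF, −20 °C; then 9 (from 2, n-BuLi, THF, −78 °C), −78 to −40 °C; aq. NH4Cl
Reagents that add atoms: none
Why: The chloromagnesium amide converts the ester into the Weinreb amide, whose chelated tetrahedral adduct with the aryllithium (bromine–lithium exchange on 2) collapses only on quench, so the ketone forms without over-addition. Addition to the carbonyl at low temperature should outrun deprotonation at C8, so the S centre is kept.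

Step 6
Reactants: 10 (S)-2-(4-allyl-2,6-dimethoxyphenoxy)-1-[4-[(tert-butyldimethylsilyl)oxy]-3,5-dimethoxyphenyl]-3-[(tert-butyldiphenylsilyl)oxy]propan-1-one
Product: 11 (1R,2S)-2-(4-allyl-2,6-dimethoxyphenoxy)-1-[4-[(tert-butyldimethylsilyl)oxy]-3,5-dimethoxyphenyl]-3-[(tert-butyldiphenylsilyl)oxy]propan-1-ol
Conditions: Zn(BH4)2, Et2O, −30 °C; aq. NH4Cl
Reagents that add atoms: none
Why: Cram-chelate-controlled reduction: zinc bridges the C7 carbonyl oxygen and O4′ on C8 (supported by an ortho-methoxy group of ring B), and hydride enters past the C8 hydrogen, away from C9, which should set 7R and hence the erythro pair. The silyl ether on O9 cannot compete as a donor, and the terminal alkene should be untouched at this temperature.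

Step 7
Reactants: 11 (1R,2S)-2-(4-allyl-2,6-dimethoxyphenoxy)-1-[4-[(tert-butyldimethylsilyl)oxy]-3,5-dimethoxyphenyl]-3-[(tert-butyldiphenylsilyl)oxy]propan-1-ol
Product: 12 (1R,2S)-2-(4-allyl-2,6-dimethoxyphenoxy)-1-(4-hydroxy-3,5-dimethoxyphenyl)propane-1,3-diol
Conditions: TBAF, AcOH, THF, 0 °C to rt
Reagents that add atoms: none
Why: Fluoride cleaves both silyl ethers (aryl–O–Si fast, alkyl–O–Si more slowly). The acetic acid buffer keeps the freed phenol protonated, so no quinone methide should form at C7 and neither stereocentre is touched.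

## Compound list

1 | 4-bromo-2,6-dimethoxyphenol | COc1cc(Br)cc(OC)c1O | starting material
2 | tert-butyl(4-bromo-2,6-dimethoxyphenoxy)dimethylsilane | COc1cc(Br)cc(OC)c1O[Si](C)(C)C(C)(C)C | intermediate
3 | methyl (R)-2,2-dimethyl-1,3-dioxolane-4-carboxylate | COC(=O)[C@H]1COC(C)(C)O1 | starting material
4 | methyl (R)-2,3-dihydroxypropanoate | COC(=O)[C@H](O)CO | intermediate
5 | methyl (R)-3-[(tert-butyldiphenylsilyl)oxy]-2-hydroxypropanoate | COC(=O)[C@H](O)CO[Si](c1ccccc1)(c1ccccc1)C(C)(C)C | intermediate
6 | 4-allyl-2,6-dimethoxyphenol | C=CCc1cc(OC)c(O)c(OC)c1 | starting material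
7 | methyl (S)-2-(4-allyl-2,6-dimethoxyphenoxy)-3-[(tert-butyldiphenylsilyl)oxy]propanoate | COC(=O)[C@@H](Oc1c(OC)cc(CC=C)cc1OC)CO[Si](c1ccccc1)(c1ccccc1)C(C)(C)C | intermediate
8 | (S)-2-(4-allyl-2,6-dimethoxyphenoxy)-3-[(tert-butyldiphenylsilyl)oxy]-N-methoxy-N-methylpropanamide | CON(C)C(=O)[C@@H](Oc1c(OC)cc(CC=C)cc1OC)CO[Si](c1ccccc1)(c1ccccc1)C(C)(C)C | intermediate
9 | [4-[(tert-butyldimethylsilyl)oxy]-3,5-dimethoxyphenyl]lithium | [Li]c1cc(OC)c(O[Si](C)(C)C(C)(C)C)c(OC)c1 | intermediate
10 | (S)-2-(4-allyl-2,6-dimethoxyphenoxy)-1-[4-[(tert-butyldimethylsilyl)oxy]-3,5-dimethoxyphenyl]-3-[(tert-butyldiphenylsilyl)oxy]propan-1-one | O=C(c1cc(OC)c(O[Si](C)(C)C(C)(C)C)c(OC)c1)[C@@H](Oc1c(OC)cc(CC=C)cc1OC)CO[Si](c1ccccc1)(c1ccccc1)C(C)(C)C | intermediate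
11 | (1R,2S)-2-(4-allyl-2,6-dimethoxyphenoxy)-1-[4-[(tert-butyldimethylsilyl)oxy]-3,5-dimethoxyphenyl]-3-[(tert-butyldiphenylsilyl)oxy]propan-1-ol | C=CCc1cc(OC)c(O[C@@H](CO[Si](c2ccccc2)(c2ccccc2)C(C)(C)C)[C@H](O)c2cc(OC)c(O[Si](C)(C)C(C)(C)C)c(OC)c2)c(OC)c1 | intermediate
12 | (1R,2S)-2-(4-allyl-2,6-dimethoxyphenoxy)-1-(4-hydroxy-3,5-dimethoxyphenyl)propane-1,3-diol | C=CCc1cc(OC)c(O[C@@H](CO)[C@H](O)c2cc(OC)c(O)c(OC)c2)c(OC)c1 | target

## Step count and risks

Total step count: 7. Longest linear sequence: 6 steps (3 → 4 → 5 → 7 → 10 → 11 → 12, steps 2 to 7); step 1 is a one-step side branch.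

**Step 4 (key step).** The redox condensation may stall with the di-ortho-substituted phenol, so that β-elimination across C8–C9 or N-alkylation of the reduced azodicarboxylate overtakes ether formation. Fallback (sulfonate displacement in place of redox condensation): from 5, the C8 hydroxyl is converted with Tf2O and 2,6-lutidine at −78 °C into methyl (R)-3-[(tert-butyldiphenylsilyl)oxy]-2-{[(trifluoromethyl)sulfonyl]oxy}propanoate F1. This is displaced with inversion by the preformed potassium salt of 6 (KHMDS, THF, −40 to 0 °C), and the sequence comes back to the route at 7.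

**Step 5.** Proton abstraction at C8 of 8 or of the forming ketone by the strongly basic aryllithium would erode the configuration, and incomplete amide formation would open the way to double addition. Fallback (base-free acyl cross-coupling): from 7, AlMe3/EtSH gives S-ethyl (S)-2-(4-allyl-2,6-dimethoxyphenoxy)-3-[(tert-butyldiphenylsilyl)oxy]propanethioate F2. Liebeskind–Srogl coupling (Pd(0), copper(I) thiophene-2-carboxylate, THF) with [4-[(tert-butyldimethylsilyl)oxy]-3,5-dimethoxyphenyl]boronic acid F3, made from 2 through 9 and triisopropyl borate, then comes back to the route at 10.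

**Step 6.** Facial selectivity may be poor if the aryl ether oxygen binds zinc too weakly, so that non-chelated polar Felkin–Anh delivery (which leads to threo) competes; warming could also let borane by-products hydroborate the allyl group. Fallback (C7 set during C–C bond formation): from 7, DIBAL-H at −78 °C gives (S)-2-(4-allyl-2,6-dimethoxyphenoxy)-3-[(tert-butyldiphenylsilyl)oxy]propanal F4. The non-chelating aryltitanium [4-[(tert-butyldimethylsilyl)oxy]-3,5-dimethoxyphenyl]tris(propan-2-olato)titanium F5, made from 9 and ClTi(OiPr)3, is then added under Felkin–Anh control with O4′ anti to the incoming aryl group. The same weak donor ability that would spoil the chelate favours this mode, which should give 7R; the sequence bypasses 10 and comes back to the route at 11.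

## Further compounds

F1 | step 4 | methyl (R)-3-[(tert-butyldiphenylsilyl)oxy]-2-{[(trifluoromethyl)sulfonyl]oxy}propanoate | COC(=O)[C@H](OS(=O)(=O)C(F)(F)F)CO[Si](c1ccccc1)(c1ccccc1)C(C)(C)C
F2 | step 5 | S-ethyl (S)-2-(4-allyl-2,6-dimethoxyphenoxy)-3-[(tert-butyldiphenylsilyl)oxy]propanethioate | CCSC(=O)[C@@H](Oc1c(OC)cc(CC=C)cc1OC)CO[Si](c1ccccc1)(c1ccccc1)C(C)(C)C
F3 | step 5 | [4-[(tert-butyldimethylsilyl)oxy]-3,5-dimethoxyphenyl]boronic acid | OB(O)c1cc(OC)c(O[Si](C)(C)C(C)(C)C)c(OC)c1
F4 | step 6 | (S)-2-(4-allyl-2,6-dimethoxyphenoxy)-3-[(tert-butyldiphenylsilyl)oxy]propanal | O=C[C@@H](Oc1c(OC)cc(CC=C)cc1OC)CO[Si](c1ccccc1)(c1ccccc1)C(C)(C)C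
F5 | step 6 | [4-[(tert-butyldimethylsilyl)oxy]-3,5-dimethoxyphenyl]tris(propan-2-olato)titanium | CC(C)O[Ti](OC(C)C)(OC(C)C)c1cc(OC)c(O[Si](C)(C)C(C)(C)C)c(OC)c1
A1 | alternative 1 | (S)-4-benzyl-3-[(4-allyl-2,6-dimethoxyphenoxy)acetyl]oxazolidin-2-one | C=CCc1cc(OC)c(OCC(=O)N2[C@@H](Cc3ccccc3)COC2=O)c(OC)c1
A2 | alternative 1 | 4-[(tert-butyldimethylsilyl)oxy]-3,5-dimethoxybenzaldehyde | O=Cc1cc(OC)c(O[Si](C)(C)C(C)(C)C)c(OC)c1
A3 | alternative 1 | (S)-4-benzyl-3-[(2S,3R)-2-(4-allyl-2,6-dimethoxyphenoxy)-3-[4-[(tert-butyldimethylsilyl)oxy]-3,5-dimethoxyphenyl]-3-hydroxypropanoyl]oxazolidin-2-one | C=CCc1cc(OC)c(O[C@H](C(=O)N2[C@@H](Cc3ccccc3)COC2=O)[C@H](O)c2cc(OC)c(O[Si](C)(C)C(C)(C)C)c(OC)c2)c(OC)c1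
A4 | alternative 2 | ethyl (E)-3-[4-[(tert-butyldimethylsilyl)oxy]-3,5-dimethoxyphenyl]acrylate | CCOC(=O)/C=C/c1cc(OC)c(O[Si](C)(C)C(C)(C)C)c(OC)c1
A5 | alternative 2 | ethyl (2S,3R)-3-[4-[(tert-butyldimethylsilyl)oxy]-3,5-dimethoxyphenyl]-2,3-dihydroxypropanoate | CCOC(=O)[C@@H](O)[C@H](O)c1cc(OC)c(O[Si](C)(C)C(C)(C)C)c(OC)c1
A6 | alternative 2 | ethyl (2S,3R)-3-[4-[(tert-butyldimethylsilyl)oxy]-3,5-dimethoxyphenyl]-3-hydroxy-2-{[(4-nitrophenyl)sulfonyl]oxy}propanoate | CCOC(=O)[C@@H](OS(=O)(=O)c1ccc(cc1)[N+](=O)[O-])[C@H](O)c1cc(OC)c(O[Si](C)(C)C(C)(C)C)c(OC)c1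
A7 | alternative 3 | ethyl 2-(4-allyl-2,6-dimethoxyphenoxy)-3-[4-[(tert-butyldimethylsilyl)oxy]-3,5-dimethoxyphenyl]-3-oxopropanoate (racemic) | CCOC(=O)C(Oc1c(OC)cc(CC=C)cc1OC)C(=O)c1cc(OC)c(O[Si](C)(C)C(C)(C)C)c(OC)c1
A8 | alternative 3 | ethyl (2R,3S)-2-(4-allyl-2,6-dimethoxyphenoxy)-3-[4-[(tert-butyldimethylsilyl)oxy]-3,5-dimethoxyphenyl]-3-hydroxypropanoate | C=CCc1cc(OC)c(O[C@@H](C(=O)OCC)[C@@H](O)c2cc(OC)c(O[Si](C)(C)C(C)(C)C)c(OC)c2)c(OC)c1
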